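All runs were computed with constants of no real substance; noise was put on by code.

1. We start from what is left. After 8.00 d the readings of the gamma run put what is left at 30.6 % of its left-handed substrate and 61.0 % of its right-handed substrate, each as a share of its own charge, the second reckoned from the right-handed product.

common to all: gas 92 mM (held)
- gamma: left-handed substrate 0.33 M; right-handed substrate 0.33 M; precatalyst 4.1 mol%; run made earlier
- zeta: left-handed substrate 0.73 M; right-handed substrate 0.73 M; precatalyst 4.1 mol%; run made earlier
- beta: left-handed substrate 0.49 M; right-handed substrate 0.49 M; precatalyst 2 mol%; run made earlier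
- flask: left-handed substrate 0.49 M; right-handed substrate 0.49 M; precatalyst 4.1 mol%; time 8.0 d

| run | time / d | left-handed product / % | right-handed product / % | left-handed substrate / % |
|---|---|---|---|---|
| gamma | 0.625 | 2.1 | 0.5 | 49.1 |
| gamma | 1.25 | 4.5 | 3.2 | 45.7 |
| gamma | 2.50 | 12.7 | 5.8 | 38.5 |
| gamma | 4.00 | 19.1 | 10.6 | 29.7 |
| gamma | 8.00 | 34.8 | 19.5 | 15.3 |
| zeta | 0.625 | 1.2 | 1.8 | 45.3 |
| zeta | 2.08 | 6.3 | 3.8 | 42.9 |
| zeta | 4.00 | 19.4 | 7.6 | 32.2 |
| zeta | 6.00 | 24.8 | 11.8 | 24.6 |
| zeta | 8.00 | 31.4 | 16.2 | 19.6 |
| beta | 1.67 | 5.6 | 3.6 | 44.2 |
| beta | 3.00 | 10.7 | 3.4 | 38.7 |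
| beta | 5.00 | 17.8 | 6.2 | 30.3 |
| beta | 6.00 | 20.8 | 11.9 | 28.0 |
| beta | 8.00 | 27.9 | 13.7 | 21.8 |

(standard deviation of a reading: 1 percentage point)
- catalyst is single-handed; left-handed substrate and right-handed substrate are mirror images of each other, charged as a racemate, each of them at the stated concentration
- at the start none of partner is dissolved
- steps thought possible: partner + catalyst + left-handed substrate -> catalyst + left-handed product; partner + catalyst + right-handed substrate -> catalyst + right-handed product; 2 partner -> homo dimer; gas <-> partner; precatalyst -> catalyst
- an excess is the difference of the two amounts in percent of their sum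
- an excess is below zero if the other one leads
1. excess of left-handed product over right-handed product in the product at 20 h
2. excess of left-handed product over right-handed product in the product at 8.0 d
3. part of the left-handed substrate and right-handed substrate charged together that has reacted at 8.0 d

2. Both product steps carry the same [catalyst][partner], so its curve cancels in the ratio of the logarithms of these two fractions. Gamma gives 2.40. This ratio of the two rate constants, the selectivity factor s, reads 2.39 in zeta and 2.59 in beta.

3. While little of a racemate has reacted, the product excess is (s − 1)/(s + 1), so we expect 41.1 % for the flask at 20 h.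

4. We replace the curve of [catalyst][partner] by its mean. The exposure E, that mean times the left-handed rate constant times time, is minus the logarithm of the left-handed fraction left: at the last reading it comes to 1.18 in gamma and 0.936 in zeta, so it reads lower in zeta. A straight line in the charge gives the flask 1.09.

5. The right-handed substrate receives E/s. For the flask we then reckon 51.3 % reacted, with excess 29.0 %.

6. The straight line is the weak link. We take [catalyst]/E as rising linearly with the demand [catalyst][substrate]; at fixed loading, charge/E is then linear in the charge squared. For the flask this gives 1.13, hence an estimate of 52.6 % reacted and excess 28.6 %.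

7. The forecast, reasoning “Selectivity should therefore be constant”, gives 42 %, 30 % and 51 %; our reforged conversion stands above its figure, and our early and final excesses stand below its figures.

8. The flask gives 40.2 %, 27.6 % and 55.0 %, inside the forecast's ranges.

    partner + catalyst + left-handed substrate → catalyst + left-handed product (k = 0.00310 L² mol⁻² s⁻¹)
    partner + catalyst + right-handed substrate → catalyst + right-handed product (k = 0.00130 L² mol⁻² s⁻¹)
    2 partner → homo dimer (k = 1.90 × 10⁻⁵ L mol⁻¹ s⁻¹)
    gas ⇌ partner, rate k4*(csat - [partner]) (kL = 1.40 × 10⁻⁵ s⁻¹)
    precatalyst → catalyst (k = 1.90 × 10⁻⁵ s⁻¹)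

Of its own charge, the flask keeps 30 % of the left-handed substrate at 8.00 d, less than the 60 % of the right-handed substrate. Raised to the power 1/s, the left-handed figure gives 60.3 % for the right-handed one. The neighbouring flask with 10 mol% of precatalyst keeps 16 % of its left-handed substrate, so s gives 46.8 % for the right-handed one, and that flask holds 47 %.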